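**Retrosynthetic overview**

1. The target is a central naphthalene, ring B (OH on B-C1, OMe on B-C8), carrying two identical 1-hydroxy-8-methoxynaphthalen-2-yl units: ring A on B-C2 and ring C on B-C4. The last bonds cut are the three phenolic MOM ethers and the B-C8 O–CH3 bond.
2. Feature used: B-C8a is the only unsubstituted carbon ortho to B-C4a (B-C4 holds ring C) and it lies next to the B-C1 oxygen. The B-C8–B-C8a bond is therefore cut, turning B-C5 to B-C8 into a but-3-enoic acid chain on a 2,4-diaryl-5-oxyphenyl ring (acid 11), closed through a dienylketene.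
3. Acid 11 comes from teraryl aldehyde 8 by a Wittig reaction with the ylide of 9. Aldehyde 8 comes from dibromide 7 and two equivalents of one boronate 5 (A = C) in a single twofold Suzuki coupling.
4. Boronate 5 comes from naphthalene-1,8-diol 1 by mono-O-methylation, MOM protection and MOM-directed lithiation/borylation at C2.
5. Ring order: the naphthalenes of A and C and the first ring of B (the benzene of 6) are bought; the only ring made is the B-C5 to B-C8 ring, in step 7.

Key step: step 7

**Remarks**

- Ar = 8-methoxy-1-(methoxymethoxy)naphthalen-2-yl. Locants written B-Cn refer to ring B numbered with OH on C1 and OMe on C8.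
- Assumption: none of the biaryl axes is configurationally stable at room temperature and the target has no stereocentre, so no stereocontrol is needed.
- All three phenols are carried as methoxymethyl (MOM) ethers. The same group directs the C2 lithiation of the outer naphthalenes, it should tolerate buffered hot Ac2O, and all three fall in one mild acid step.
- An E/Z mixture of acid 11 is acceptable, because step 7 equilibrates the alkene geometry.

**Route**

Step 1
Reactants: 1 naphthalene-1,8-diol
Product: 2 8-methoxynaphthalen-1-ol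
Conditions: MeI (1.05 equiv), K2CO3, acetone, reflux
Reagents that add atoms: iodomethane CI
Why: Williamson O-methylation; the peri hydrogen bond makes the first OH acidic and then ties the remaining OH to the new OMe group, so alkylation should stop at the monoether.

Step 2
Reactants: 2 8-methoxynaphthalen-1-ol
Product: 3 1-methoxy-8-(methoxymethoxy)naphthalene
Conditions: NaH, DMF, 0 °C; MOMCl, 0 °C to rt
Reagents that add atoms: chloromethyl methyl ether COCCl
Why: MOM ether formation by alkylation of the sodium naphthoxide; NaH is chosen because the peri-hydrogen-bonded OH reacts sluggishly under amine bases.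

Step 3
Reactants: 3 1-methoxy-8-(methoxymethoxy)naphthalene
Product: 5 2-Ar-4,4,5,5-tetramethyl-1,3,2-dioxaborolane, via aryllithium 4 (not isolated)
Conditions: n-BuLi, TMEDA, Et2O, 0 °C to rt; i-PrOBpin, −78 °C to rt; aq NH4Cl
Reagents that add atoms: 2-isopropoxy-4,4,5,5-tetramethyl-1,3,2-dioxaborolane CC(C)OB1OC(C)(C)C(C)(C)O1
Why: Directed ortho metalation followed by borylation of the aryllithium; the chelating OCH2OCH3 group outranks OMe as a director and the peri position is occupied, so C2 rather than C7 should be metalated.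

Step 4
Reactants: 6 2,4-dibromo-5-hydroxybenzaldehyde
Product: 7 2,4-dibromo-5-(methoxymethoxy)benzaldehyde
Conditions: MOMCl, i-Pr2NEt, CH2Cl2, 0 °C to rt
Reagents that add atoms: chloromethyl methyl ether COCCl
Why: MOM ether formation of an acidic ortho-bromophenol under amine base; the aldehyde and both C–Br bonds are inert to these conditions.

Step 5
Reactants: 7 2,4-dibromo-5-(methoxymethoxy)benzaldehyde; 5 2-Ar-4,4,5,5-tetramethyl-1,3,2-dioxaborolane (2.5 equiv)
Product: 8 2,4-bis(Ar)-5-(methoxymethoxy)benzaldehyde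
Conditions: Pd(OAc)2 (5 mol %), SPhos (10 mol %), K3PO4, toluene/H2O, 90 °C
Reagents that add atoms: none
Why: Twofold Suzuki–Miyaura coupling; the SPhos-ligated zerovalent palladium catalyst suits ortho-substituted partners, and because one boronate serves both C–Br sites no site selectivity is required.

Step 6
Reactants: 8 2,4-bis(Ar)-5-(methoxymethoxy)benzaldehyde; 9 (2-carboxyethyl)triphenylphosphonium bromide
Product: 11 (E)-4-[2,4-bis(Ar)-5-(methoxymethoxy)phenyl]but-3-enoic acid, via ylide carboxylate 10 (not isolated)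
Conditions: 9, NaN(SiMe3)2 (2 equiv per 9), THF, 0 °C; then 8, −78 °C to rt; cold 1 M HCl to pH 4
Reagents that add atoms: none
Why: Wittig olefination with the carboxylate-bearing ylide, which typically favours the E-4-arylbut-3-enoic acid; the aldehyde has no enolizable hydrogen and the MOM ethers tolerate the base and the brief cold acidification.

Step 7
Reactants: 11 (E)-4-[2,4-bis(Ar)-5-(methoxymethoxy)phenyl]but-3-enoic acid
Product: 16 8-(methoxymethoxy)-5,7-bis(Ar)naphthalen-1-yl acetate (acetoxy on B-C8), via mixed anhydride 12 (not isolated), via Z-dienylketene 13 (not isolated), via cyclohexadienone 14 (not isolated), via free naphthol 15 (not isolated)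
Conditions: Ac2O, NaOAc (anhydrous, 3 equiv), 120–140 °C, N2
Reagents that add atoms: acetic anhydride CC(=O)OC(C)=O
Why: Ac2O converts the acid into mixed anhydride 12, whose acetate-mediated enolization (through the conjugated but-2-enoyl isomer) lets the E alkene reach the Z geometry and whose loss of acetic acid gives aryl dienylketene 13. A thermal six-electron disrotatory electrocyclization of 13 (aryl B-C8a=B-C4a, B-C5=B-C6, ketene B-C7=B-C8) forms the B-C8–B-C8a bond and closes the six-membered B-C5 to B-C8 ring as dienone 14, which tautomerizes to naphthol 15 and is acetylated to 16. The closest known reaction type is the Ac2O/NaOAc cyclization of 4-arylbut-3-enoic acids to 1-naphthyl acetates that ends the Stobbe naphthol synthesis. No stereocentre remains, since the sp3 carbon B-C8a of 14 is erased on aromatization. The selectivity needed is the site of closure: the other ortho carbon (B-C4) carries ring C and closure onto ring C would require an eight-membered transition state, so only B-C8a can react. That carbon is also activated by the adjacent B-C1 oxygen, so a competing acylium (Friedel–Crafts) path would give the same product.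

Step 8
Reactants: 16 8-(methoxymethoxy)-5,7-bis(Ar)naphthalen-1-yl acetate
Product: 15 8-(methoxymethoxy)-5,7-bis(Ar)naphthalen-1-ol
Conditions: K2CO3 (cat.), MeOH/THF, rt
Reagents that add atoms: none
Why: Base-catalysed transesterification of the aryl acetate with methanol; MOM and methyl ethers are inert to carbonate in methanol.

Step 9
Reactants: 15 8-(methoxymethoxy)-5,7-bis(Ar)naphthalen-1-ol
Product: 17 8-methoxy-1-(methoxymethoxy)-2,4-bis(Ar)naphthalene
Conditions: NaH, DMF, 0 °C; MeI, 0 °C to rt
Reagents that add atoms: iodomethane CI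
Why: Williamson O-methylation of the only free hydroxyl; NaH breaks its peri hydrogen bond to the B-C1 oxygen and no other acidic site is present.

Step 10
Reactants: 17 8-methoxy-1-(methoxymethoxy)-2,4-bis(Ar)naphthalene
Product: 18 8,8',8''-trimethoxy-[2,2':4',2''-ternaphthalene]-1,1',1''-triol (target)
Conditions: conc. aq HCl (excess), MeOH/THF (degassed), 45 °C
Reagents that add atoms: none
Why: Acid-catalysed acetal exchange with methanol removes the three MOM groups; aryl methyl ethers and biaryl bonds are stable to dilute HCl, and degassed solvent guards the electron-rich naphthols against air oxidation.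

**Compound list**

1 | naphthalene-1,8-diol | Oc1cccc2cccc(O)c12 | starting material
2 | 8-methoxynaphthalen-1-ol | COc1cccc2cccc(O)c12 | intermediate
3 | 1-methoxy-8-(methoxymethoxy)naphthalene | COCOc1cccc2cccc(OC)c12 | intermediate
4 | [8-methoxy-1-(methoxymethoxy)naphthalen-2-yl]lithium | [Li]c1ccc2cccc(OC)c2c1OCOC | intermediate
5 | 2-[8-methoxy-1-(methoxymethoxy)naphthalen-2-yl]-4,4,5,5-tetramethyl-1,3,2-dioxaborolane | COCOc1c(B2OC(C)(C)C(C)(C)O2)ccc2cccc(OC)c12 | intermediate
6 | 2,4-dibromo-5-hydroxybenzaldehyde | O=Cc1cc(O)c(Br)cc1Br | starting material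
7 | 2,4-dibromo-5-(methoxymethoxy)benzaldehyde | O=Cc1cc(OCOC)c(Br)cc1Br | intermediate
8 | 2,4-bis[8-methoxy-1-(methoxymethoxy)naphthalen-2-yl]-5-(methoxymethoxy)benzaldehyde | O=Cc1cc(OCOC)c(-c2ccc3cccc(OC)c3c2OCOC)cc1-c4ccc5cccc(OC)c5c4OCOC | intermediate
9 | (2-carboxyethyl)triphenylphosphonium bromide | OC(=O)CC[P+](c1ccccc1)(c1ccccc1)c1ccccc1.[Br-] | starting material
10 | sodium 3-(triphenylphosphoranylidene)propanoate | [Na+].[O-]C(=O)CC=P(c1ccccc1)(c1ccccc1)c1ccccc1 | intermediate
11 | (E)-4-{2,4-bis[8-methoxy-1-(methoxymethoxy)naphthalen-2-yl]-5-(methoxymethoxy)phenyl}but-3-enoic acid | OC(=O)C/C=C/c1cc(OCOC)c(-c2ccc3cccc(OC)c3c2OCOC)cc1-c4ccc5cccc(OC)c5c4OCOC | intermediate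
12 | acetic (E)-4-{2,4-bis[8-methoxy-1-(methoxymethoxy)naphthalen-2-yl]-5-(methoxymethoxy)phenyl}but-3-enoic anhydride | CC(=O)OC(=O)C/C=C/c1cc(OCOC)c(-c2ccc3cccc(OC)c3c2OCOC)cc1-c4ccc5cccc(OC)c5c4OCOC | intermediate
13 | (3Z)-4-{2,4-bis[8-methoxy-1-(methoxymethoxy)naphthalen-2-yl]-5-(methoxymethoxy)phenyl}buta-1,3-dien-1-one | O=C=C/C=C\c1cc(OCOC)c(-c2ccc3cccc(OC)c3c2OCOC)cc1-c4ccc5cccc(OC)c5c4OCOC | intermediate
14 | 8-(methoxymethoxy)-5,7-bis[8-methoxy-1-(methoxymethoxy)naphthalen-2-yl]naphthalen-1(8aH)-one (racemic, transient) | O=C1C=CC=C2C(-c6ccc7cccc(OC)c7c6OCOC)=CC(-c3ccc4cccc(OC)c4c3OCOC)=C(OCOC)C12 | intermediate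
15 | 8-(methoxymethoxy)-5,7-bis[8-methoxy-1-(methoxymethoxy)naphthalen-2-yl]naphthalen-1-ol | Oc1cccc2c(-c6ccc7cccc(OC)c7c6OCOC)cc(-c3ccc4cccc(OC)c4c3OCOC)c(OCOC)c12 | intermediate
16 | 8-(methoxymethoxy)-5,7-bis[8-methoxy-1-(methoxymethoxy)naphthalen-2-yl]naphthalen-1-yl acetate | CC(=O)Oc1cccc2c(-c6ccc7cccc(OC)c7c6OCOC)cc(-c3ccc4cccc(OC)c4c3OCOC)c(OCOC)c12 | intermediate
17 | 8-methoxy-1-(methoxymethoxy)-2,4-bis[8-methoxy-1-(methoxymethoxy)naphthalen-2-yl]naphthalene | COc1cccc2c(-c6ccc7cccc(OC)c7c6OCOC)cc(-c3ccc4cccc(OC)c4c3OCOC)c(OCOC)c12 | intermediate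
18 | 8,8',8''-trimethoxy-[2,2':4',2''-ternaphthalene]-1,1',1''-triol (CNP0482979.0) | COc1cccc2ccc(-c3cc(-c4ccc5cccc(OC)c5c4O)c4cccc(OC)c4c3O)c(O)c12 | target

**Step count**

Total: 10 steps. Longest linear sequence: 9 steps (steps 1, 2, 3, 5, 6, 7, 8, 9, 10 from naphthalene-1,8-diol).

**Steps most likely to fail**

Step 7. The E alkene may reach the Z geometry too slowly, so that the ketene oligomerizes or the anhydride decarboxylates. Closure beside the B-C1 OMOM group may be slow, and the MOM acetals may undergo acetolysis in hot Ac2O. The fallback replaces the ketene electrocyclization by an ionic acylation followed by dehydrogenation, which has no alkene-geometry requirement. It sets out from acid 11. Hydrogenation of the alkene (H2, palladium on carbon, EtOAc) should give 4-{2,4-bis[8-methoxy-1-(methoxymethoxy)naphthalen-2-yl]-5-(methoxymethoxy)phenyl}butanoic acid F1. Friedel–Crafts ring closure through the mixed trifluoroacetic anhydride ((CF3CO)2O, 2,6-di-tert-butylpyridine, CH2Cl2, 0 °C) at the same single open ortho carbon should give 8-(methoxymethoxy)-5,7-bis[8-methoxy-1-(methoxymethoxy)naphthalen-2-yl]-3,4-dihydronaphthalen-1(2H)-one F2. Enol silylation (LiN(SiMe3)2, Me3SiCl, THF, −78 °C) should give trimethyl({8-(methoxymethoxy)-5,7-bis[8-methoxy-1-(methoxymethoxy)naphthalen-2-yl]-3,4-dihydronaphthalen-1-yl}oxy)silane F3. Saegusa–Ito dehydrogenation with Pd(OAc)2 in MeCN should then give 8-(methoxymethoxy)-5,7-bis[8-methoxy-1-(methoxymethoxy)naphthalen-2-yl]naphthalen-1(4H)-one F4, which tautomerizes in the flask to naphthol 15. The route is rejoined at 15, before step 9.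

Step 5. Protodeboronation of the ortho-alkoxy naphthylboronate in hot aqueous base may outpace the second, more hindered coupling at the C–Br flanked by the OMOM group, so the reaction stalls after one arylation. The fallback is a base-free organozinc coupling. It sets out from 3 and 7. Lithiation of 3 as in step 3 gives aryllithium 4, and transmetalation with ZnCl2 (THF, −78 °C to rt) should give chlorido[8-methoxy-1-(methoxymethoxy)naphthalen-2-yl]zinc F5. Negishi coupling of F5 (3 equiv) with dibromide 7 (Pd2(dba)3, XPhos, THF, 60 °C), which tolerates the aldehyde, should return to the route at 8.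

Step 3. Deprotonation may compete at C7 next to the OMe group, or the base may attack the acetal, so the boronate forms as a regioisomeric mixture or in low conversion. The fallback uses electrophilic halogenation in place of metalation. It sets out from 2. Amine-mediated ortho-bromination (NBS, cat. i-Pr2NH, CH2Cl2, 0 °C) should give 2-bromo-8-methoxynaphthalen-1-ol F6. MOM protection (NaH, MOMCl, DMF) should give 2-bromo-8-methoxy-1-(methoxymethoxy)naphthalene F7. Miyaura borylation (B2pin2, Pd(dppf)Cl2, KOAc, dioxane, 90 °C) should return to the route at 5.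

**Further compounds**

F1 | step 7 | 4-{2,4-bis[8-methoxy-1-(methoxymethoxy)naphthalen-2-yl]-5-(methoxymethoxy)phenyl}butanoic acid | OC(=O)CCCc1cc(OCOC)c(-c2ccc3cccc(OC)c3c2OCOC)cc1-c4ccc5cccc(OC)c5c4OCOC
F2 | step 7 | 8-(methoxymethoxy)-5,7-bis[8-methoxy-1-(methoxymethoxy)naphthalen-2-yl]-3,4-dihydronaphthalen-1(2H)-one | O=C1CCCc2c(-c6ccc7cccc(OC)c7c6OCOC)cc(-c3ccc4cccc(OC)c4c3OCOC)c(OCOC)c12
F3 | step 7 | trimethyl({8-(methoxymethoxy)-5,7-bis[8-methoxy-1-(methoxymethoxy)naphthalen-2-yl]-3,4-dihydronaphthalen-1-yl}oxy)silane | C[Si](C)(C)OC1=CCCc2c(-c6ccc7cccc(OC)c7c6OCOC)cc(-c3ccc4cccc(OC)c4c3OCOC)c(OCOC)c12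
F4 | step 7 | 8-(methoxymethoxy)-5,7-bis[8-methoxy-1-(methoxymethoxy)naphthalen-2-yl]naphthalen-1(4H)-one | O=C1C=CCc2c(-c6ccc7cccc(OC)c7c6OCOC)cc(-c3ccc4cccc(OC)c4c3OCOC)c(OCOC)c12
F5 | step 5 | chlorido[8-methoxy-1-(methoxymethoxy)naphthalen-2-yl]zinc | Cl[Zn]c1ccc2cccc(OC)c2c1OCOC
F6 | step 3 | 2-bromo-8-methoxynaphthalen-1-ol | COc1cccc2ccc(Br)c(O)c12
F7 | step 3 | 2-bromo-8-methoxy-1-(methoxymethoxy)naphthalene | COCOc1c(Br)ccc2cccc(OC)c12
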